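## Retrosynthetic overview

1. Target ⇐ TES removal; the C3–C2 bond and both C2/C3 stereocentres come from a catalyst-controlled Mukaiyama addition of a propanoate silyl ketene acetal to a 1,2-dioxan-3-yl cation (from the peroxy-lactol acetate).
2. The 1,2-dioxane (formed last) ⇐ stereospecific peroxidative ring expansion (3 → 6) of a 2,2-dialkylcyclopropanecarbaldehyde with H2O2, with inversion at the future C6.
3. Cyclopropane ⇐ Charette cyclopropanation of a (Z)-trisubstituted allylic alcohol ⇐ B-alkyl Suzuki coupling of a tertiary vinyl carbinol with (Z)-3-iodobut-2-en-1-ol.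
4. (S)-Tertiary carbinol with its exocyclic methylene ⇐ Sharpless epoxidation and iodide/zinc 1,3-transposition of a tetrasubstituted cyclohexenylmethanol ⇐ bromoformylation and vinylation of 2,2-dimethylcyclohexanone.
5. Ring order: cyclohexane (bought as 2-methylcyclohexanone) → cyclopropane → 1,2-dioxane.

Assumption: racemic 2-methylcyclohexanone is used (its stereocentre is destroyed in step 1), and the catalyst enantiomer that gives 3S in step 15 is assigned on a model peroxy-acetate.

## Route

Step 1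
Reactants: 1 2-methylcyclohexan-1-one
Product: 3 2,2-dimethylcyclohexan-1-one, via potassium enolate 2 (not isolated)
Conditions: t-BuOK, t-BuOH–THF, 25 °C; then MeI, 0 → 25 °C; distillation
Reagents that add atoms: iodomethane (CI)
Why: Thermodynamic enolate alkylation: equilibrating conditions give the more substituted enolate 2, which is C-methylated at the tertiary carbon; the stereocentre of racemic 1 is destroyed.

Step 2
Reactants: 3 2,2-dimethylcyclohexan-1-one
Product: 5 2-bromo-3,3-dimethylcyclohex-1-ene-1-carbaldehyde, via iminium bromide 4 (not isolated)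
Conditions: PBr3, DMF, CHCl3, 0 → 60 °C; then aq. NaHCO3
Reagents that add atoms: N,N-dimethylformamide (CN(C)C=O); phosphorus tribromide (BrP(Br)Br); water (O)
Why: Vilsmeier–Haack–Arnold bromoformylation: the only enolisable position is formylated and the carbonyl oxygen is exchanged for bromide, then work-up hydrolyses iminium salt 4.

Step 3
Reactants: 5 2-bromo-3,3-dimethylcyclohex-1-ene-1-carbaldehyde; 6 potassium ethenyltrifluoroborate
Product: 7 2-ethenyl-3,3-dimethylcyclohex-1-ene-1-carbaldehyde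
Conditions: PdCl2(dppf) (5 mol %), Cs2CO3, THF–H2O 9:1, 80 °C
Reagents that add atoms: none
Why: Suzuki–Miyaura coupling of an activated β-bromo enal with a vinyltrifluoroborate; no stereocentre is involved.

Step 4
Reactants: 7 2-ethenyl-3,3-dimethylcyclohex-1-ene-1-carbaldehyde
Product: 8 (2-ethenyl-3,3-dimethylcyclohex-1-en-1-yl)methanol
Conditions: NaBH4, CeCl3·7H2O, MeOH, 0 °C
Reagents that add atoms: none
Why: Luche 1,2-reduction of the dienal gives the tetrasubstituted allylic alcohol needed for a directed epoxidation.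

Step 5
Reactants: 8 (2-ethenyl-3,3-dimethylcyclohex-1-en-1-yl)methanol
Product: 9 [(1S,6S)-6-ethenyl-5,5-dimethyl-7-oxabicyclo[4.1.0]heptan-1-yl]methanol
Conditions: Ti(Oi-Pr)4 (10 mol %), L-(+)-diethyl tartrate (12 mol %), t-BuOOH, 4 Å MS, CH2Cl2, −25 °C
Reagents that add atoms: tert-butyl hydroperoxide (CC(C)(C)OO)
Why: Sharpless asymmetric epoxidation of a tetrasubstituted allylic alcohol: L-(+)-tartrate delivers oxygen to the face that makes the vinyl-bearing epoxide carbon S, which sets the carbinol stereocentre of the target.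

Step 6
Reactants: 9 [(1S,6S)-6-ethenyl-5,5-dimethyl-7-oxabicyclo[4.1.0]heptan-1-yl]methanol
Product: 11 (1S)-1-ethenyl-2,2-dimethyl-6-methylidenecyclohexan-1-ol, via epoxy iodide 10 (not isolated)
Conditions: PPh3, imidazole, I2, THF, 0 °C; then activated Zn, EtOH, 50 °C
Reagents that add atoms: none
Why: Appel iodination then zinc-mediated reductive β-elimination (1,3-transposition of a 2,3-epoxy alcohol) unveils the tertiary alcohol and the exocyclic methylene; the C–O bond at the stereocentre is never broken, so S is retained.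

Step 7
Reactants: 11 (1S)-1-ethenyl-2,2-dimethyl-6-methylidenecyclohexan-1-ol
Product: 12 {[(1S)-1-ethenyl-2,2-dimethyl-6-methylidenecyclohexyl]oxy}triethylsilane
Conditions: Et3SiOTf, 2,6-lutidine, CH2Cl2, −78 → 0 °C
Reagents that add atoms: triethylsilyl trifluoromethanesulfonate (CC[Si](CC)(CC)OS(=O)(=O)C(F)(F)F)
Why: Silyl ether formation on the hindered tertiary alcohol; it prevents hydroxyl-directed cyclopropanation of the ring methylene in step 10 and 5-exo etherification in step 12.

Step 8
Reactants: 13 but-2-yn-1-ol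
Product: 15 (2Z)-3-iodobut-2-en-1-ol, via cyclic alkenylaluminate 14 (not isolated)
Conditions: Red-Al, THF, 0 → 25 °C; then I2, −78 → 0 °C
Reagents that add atoms: iodine (II)
Why: Alkoxide-directed trans-hydroalumination of the propargylic alcohol followed by iodinolysis with retention gives the Z vinyl iodide only.

Step 9
Reactants: 12 {[(1S)-1-ethenyl-2,2-dimethyl-6-methylidenecyclohexyl]oxy}triethylsilane; 15 (2Z)-3-iodobut-2-en-1-ol
Product: 17 (2Z)-5-[(1S)-2,2-dimethyl-6-methylidene-1-(triethylsilyloxy)cyclohexyl]-3-methylpent-2-en-1-ol, via alkylborane 16 (not isolated)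
Conditions: 9-BBN, THF, 0 → 25 °C; then PdCl2(dppf) (5 mol %), AsPh3, aq. K3PO4, DMF, 25 °C
Reagents that add atoms: none
Why: 9-BBN hydroborates the monosubstituted vinyl group in preference to the hindered 1,1-disubstituted methylene, and the B-alkyl Suzuki–Miyaura coupling keeps the Z geometry of the iodide.

Step 10
Reactants: 17 (2Z)-5-[(1S)-2,2-dimethyl-6-methylidene-1-(triethylsilyloxy)cyclohexyl]-3-methylpent-2-en-1-ol
Product: 18 [(1S,2R)-2-{2-[(1S)-2,2-dimethyl-6-methylidene-1-(triethylsilyloxy)cyclohexyl]ethyl}-2-methylcyclopropyl]methanol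
Conditions: Et2Zn, CH2I2, DME, (4R,5R)-2-butyl-N,N,N′,N′-tetramethyl-1,3,2-dioxaborolane-4,5-dicarboxamide (1.2 equiv), CH2Cl2, −10 → 25 °C; aq. NH4Cl then NaOH work-up
Reagents that add atoms: diiodomethane (ICI)
Why: Charette asymmetric Simmons–Smith cyclopropanation: the zinc alkoxide/dioxaborolane complex delivers CH2 syn to one face of the allylic alcohol, and together with the Z geometry this fixes the quaternary carbon as 2R (the future C6); minor diastereomers from imperfect ee are removed by chromatography.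

Step 11
Reactants: 18 [(1S,2R)-2-{2-[(1S)-2,2-dimethyl-6-methylidene-1-(triethylsilyloxy)cyclohexyl]ethyl}-2-methylcyclopropyl]methanol
Product: 19 (1S,2R)-2-{2-[(1S)-2,2-dimethyl-6-methylidene-1-(triethylsilyloxy)cyclohexyl]ethyl}-2-methylcyclopropane-1-carbaldehyde
Conditions: Dess–Martin periodinane, NaHCO3, CH2Cl2, 0 → 25 °C
Reagents that add atoms: none
Why: Dess–Martin oxidation of the primary alcohol; the quaternary stereocentre cannot epimerise.

Step 12
Reactants: 19 (1S,2R)-2-{2-[(1S)-2,2-dimethyl-6-methylidene-1-(triethylsilyloxy)cyclohexyl]ethyl}-2-methylcyclopropane-1-carbaldehyde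
Product: 21 (6S)-6-{2-[(1S)-2,2-dimethyl-6-methylidene-1-(triethylsilyloxy)cyclohexyl]ethyl}-6-methyl-1,2-dioxan-3-ol (C3 epimers), via hydroperoxy aldehyde 20 (not isolated)
Conditions: H2O2 (ca. 2 M in Et2O, 10 equiv), pyrrolidine (20 mol %), CF3CO2H (20 mol %), CH2Cl2, 0 → 20 °C
Reagents that add atoms: hydrogen peroxide (OO)
Why: Proposed new method: the aldehyde condenses with the ammonium salt to a cyclopropyl iminium ion whose π* is conjugated with the C1–C2 Walsh bond; H2O2 (α-effect nucleophile) attacks the more substituted carbon C2 anti to the breaking C1–C2 bond (SN2-like, inversion, with tertiary-cation character in the transition state); the enamine is protonated and hydrolysed to hydroperoxy aldehyde 20, which closes to the peroxy-hemiacetal, so the cyclopropane is expanded to the 1,2-dioxane and its stereocentre becomes C6 with the spatial arrangement of the target (6S here only because CIP ranks change); the closest known reactions are iminium-activated ring opening of cyclopropanecarbaldehydes by halide, the invertive Lewis-acid opening of tertiary oxetanes and epoxides by H2O2, and the cobalt/O2 radical ring expansion of cyclobutanols to 1,2-dioxan-3-ols.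

Step 13
Reactants: 21 (6S)-6-{2-[(1S)-2,2-dimethyl-6-methylidene-1-(triethylsilyloxy)cyclohexyl]ethyl}-6-methyl-1,2-dioxan-3-ol
Product: 22 (6S)-6-{2-[(1S)-2,2-dimethyl-6-methylidene-1-(triethylsilyloxy)cyclohexyl]ethyl}-6-methyl-1,2-dioxan-3-yl acetate (C3 epimers)
Conditions: Ac2O, pyridine, DMAP (5 mol %), CH2Cl2, 0 °C
Reagents that add atoms: acetic anhydride (CC(=O)OC(C)=O)
Why: Acetylation of the peroxy-hemiacetal hydroxyl gives the leaving group for peroxycarbenium formation; the C3 epimer ratio is irrelevant because C3 becomes planar in step 15.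

Step 14
Reactants: 23 methyl propanoate
Product: 25 (E)-[(1-methoxyprop-1-en-1-yl)oxy]trimethylsilane, via lithium enolate 24 (not isolated)
Conditions: LDA, THF, −78 °C; then Me3SiCl, −78 → 25 °C; distillation
Reagents that add atoms: chlorotrimethylsilane (C[Si](C)(C)Cl)
Why: Kinetic ester enolisation in THF gives the enolate with methyl trans to O–Li, and O-silylation gives the E silyl ketene acetal.

Step 15
Reactants: 22 (6S)-6-{2-[(1S)-2,2-dimethyl-6-methylidene-1-(triethylsilyloxy)cyclohexyl]ethyl}-6-methyl-1,2-dioxan-3-yl acetate; 25 (E)-[(1-methoxyprop-1-en-1-yl)oxy]trimethylsilane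
Product: 26 methyl (2S)-2-[(3S,6R)-6-{2-[(1S)-2,2-dimethyl-6-methylidene-1-(triethylsilyloxy)cyclohexyl]ethyl}-6-methyl-1,2-dioxan-3-yl]propanoate
Conditions: imidodiphosphorimidate (IDPi) Brønsted acid (3 mol %, the enantiomer that gives 3S), toluene, −78 °C
Reagents that add atoms: none
Why: Proposed new method: the chiral acid is silylated by 25 and ionises the anomeric acetate to a 1,2-dioxan-3-ylium (peroxycarbenium) ion paired with the confined chiral anion, which shields one face of C3 and orients the E ketene acetal in an open antiperiplanar transition state, so C3 (S) and C2 (S, 2,3-anti) are set by the catalyst because the 6,6-dialkyl centre gives almost no substrate bias; the closest known reactions are IDPi-catalysed additions of silyl ketene acetals to cyclic oxocarbenium ions from lactol acetates (Mukaiyama type) and achiral Lewis-acid additions of silyl ketene acetals to 3-acetoxy-1,2-dioxanes.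

Step 16
Reactants: 26 methyl (2S)-2-[(3S,6R)-6-{2-[(1S)-2,2-dimethyl-6-methylidene-1-(triethylsilyloxy)cyclohexyl]ethyl}-6-methyl-1,2-dioxan-3-yl]propanoate
Product: 27 methyl (2S)-2-[(3S,6R)-6-{2-[(1S)-1-hydroxy-2,2-dimethyl-6-methylidenecyclohexyl]ethyl}-6-methyl-1,2-dioxan-3-yl]propanoate
Conditions: HF·pyridine, pyridine, THF, 0 → 25 °C
Reagents that add atoms: none
Why: Fluoride desilylation under non-basic conditions, so the β-peroxy ester does not undergo retro-oxa-Michael opening or C2 epimerisation and the peroxide is untouched.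

## Compound list

1 | 2-methylcyclohexan-1-one (racemic) | CC1CCCCC1=O | starting material
2 | potassium 2-methylcyclohex-1-en-1-olate | CC1=C([O-])CCCC1.[K+] | intermediate
3 | 2,2-dimethylcyclohexan-1-one | CC1(C)CCCCC1=O | intermediate
4 | N-[(2-bromo-3,3-dimethylcyclohex-1-en-1-yl)methylidene]-N-methylmethanaminium bromide | C[N+](C)=CC1=C(Br)C(C)(C)CCC1.[Br-] | intermediate
5 | 2-bromo-3,3-dimethylcyclohex-1-ene-1-carbaldehyde | O=CC1=C(Br)C(C)(C)CCC1 | intermediate
6 | potassium ethenyltrifluoroborate | C=C[B-](F)(F)F.[K+] | starting material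
7 | 2-ethenyl-3,3-dimethylcyclohex-1-ene-1-carbaldehyde | O=CC1=C(C=C)C(C)(C)CCC1 | intermediate
8 | (2-ethenyl-3,3-dimethylcyclohex-1-en-1-yl)methanol | OCC1=C(C=C)C(C)(C)CCC1 | intermediate
9 | [(1S,6S)-6-ethenyl-5,5-dimethyl-7-oxabicyclo[4.1.0]heptan-1-yl]methanol | OC[C@@]12CCCC(C)(C)[C@]1(C=C)O2 | intermediate
10 | (1R,6S)-6-ethenyl-1-(iodomethyl)-5,5-dimethyl-7-oxabicyclo[4.1.0]heptane | IC[C@@]12CCCC(C)(C)[C@]1(C=C)O2 | intermediate
11 | (1S)-1-ethenyl-2,2-dimethyl-6-methylidenecyclohexan-1-ol | C=C1CCCC(C)(C)[C@@]1(O)C=C | intermediate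
12 | {[(1S)-1-ethenyl-2,2-dimethyl-6-methylidenecyclohexyl]oxy}triethylsilane | C=C1CCCC(C)(C)[C@@]1(O[Si](CC)(CC)CC)C=C | intermediate
13 | but-2-yn-1-ol | CC#CCO | starting material
14 | sodium 2,2-bis(2-methoxyethoxy)-3-methyl-2,5-dihydro-1,2-oxaluminol-2-uide | CC1=CCO[Al-]1(OCCOC)OCCOC.[Na+] | intermediate
15 | (2Z)-3-iodobut-2-en-1-ol | C/C(I)=C/CO | intermediate
16 | 9-{2-[(1S)-2,2-dimethyl-6-methylidene-1-(triethylsilyloxy)cyclohexyl]ethyl}-9-borabicyclo[3.3.1]nonane | C=C1CCCC(C)(C)[C@@]1(O[Si](CC)(CC)CC)CCB1C2CCCC1CCC2 | intermediate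
17 | (2Z)-5-[(1S)-2,2-dimethyl-6-methylidene-1-(triethylsilyloxy)cyclohexyl]-3-methylpent-2-en-1-ol | C=C1CCCC(C)(C)[C@@]1(O[Si](CC)(CC)CC)CC/C(C)=C\CO | intermediate
18 | [(1S,2R)-2-{2-[(1S)-2,2-dimethyl-6-methylidene-1-(triethylsilyloxy)cyclohexyl]ethyl}-2-methylcyclopropyl]methanol | C=C1CCCC(C)(C)[C@@]1(O[Si](CC)(CC)CC)CC[C@]1(C)C[C@@H]1CO | intermediate
19 | (1S,2R)-2-{2-[(1S)-2,2-dimethyl-6-methylidene-1-(triethylsilyloxy)cyclohexyl]ethyl}-2-methylcyclopropane-1-carbaldehyde | C=C1CCCC(C)(C)[C@@]1(O[Si](CC)(CC)CC)CC[C@]1(C)C[C@@H]1C=O | intermediate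
20 | (4S)-6-[(1S)-2,2-dimethyl-6-methylidene-1-(triethylsilyloxy)cyclohexyl]-4-hydroperoxy-4-methylhexanal | C=C1CCCC(C)(C)[C@@]1(O[Si](CC)(CC)CC)CC[C@](C)(OO)CCC=O | intermediate
21 | (6S)-6-{2-[(1S)-2,2-dimethyl-6-methylidene-1-(triethylsilyloxy)cyclohexyl]ethyl}-6-methyl-1,2-dioxan-3-ol (C3 epimers) | C=C1CCCC(C)(C)[C@@]1(O[Si](CC)(CC)CC)CC[C@@]1(C)CCC(O)OO1 | intermediate
22 | (6S)-6-{2-[(1S)-2,2-dimethyl-6-methylidene-1-(triethylsilyloxy)cyclohexyl]ethyl}-6-methyl-1,2-dioxan-3-yl acetate (C3 epimers) | C=C1CCCC(C)(C)[C@@]1(O[Si](CC)(CC)CC)CC[C@@]1(C)CCC(OC(C)=O)OO1 | intermediate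
23 | methyl propanoate | CCC(=O)OC | starting material
24 | lithium 1-methoxyprop-1-en-1-olate (methyl trans to O–Li) | C/C=C(\OC)[O-].[Li+] | intermediate
25 | (E)-[(1-methoxyprop-1-en-1-yl)oxy]trimethylsilane | C/C=C(\OC)O[Si](C)(C)C | intermediate
26 | methyl (2S)-2-[(3S,6R)-6-{2-[(1S)-2,2-dimethyl-6-methylidene-1-(triethylsilyloxy)cyclohexyl]ethyl}-6-methyl-1,2-dioxan-3-yl]propanoate | C=C1CCCC(C)(C)[C@@]1(O[Si](CC)(CC)CC)CC[C@@]1(C)CC[C@@H]([C@H](C)C(=O)OC)OO1 | intermediate
27 | methyl (2S)-2-[(3S,6R)-6-{2-[(1S)-1-hydroxy-2,2-dimethyl-6-methylidenecyclohexyl]ethyl}-6-methyl-1,2-dioxan-3-yl]propanoate | C=C1CCCC(C)(C)[C@@]1(O)CC[C@@]1(C)CC[C@@H]([C@H](C)C(=O)OC)OO1 | target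

## Step count and risk

Total step count: 16. Longest linear sequence: 14 (steps 1–7, 9–13, 15, 16).

Three steps most likely to fail:

Step 12 (proposed new method). The iminium-activated opening may be slow at a non-donor cyclopropane, may leak through a free tertiary cation and erode the configuration at C6, or may give elimination. The fallback uses only known chemistry, sets out from 17 and comes back at 21. Chemoselective Lemieux–Johnson cleavage of the unhindered trisubstituted alkene of 17 (OsO4 cat., NaIO4, 2,6-lutidine, dioxane–water) gives 4-[(1S)-2,2-dimethyl-6-methylidene-1-(triethylsilyloxy)cyclohexyl]butan-2-one F3. Spiroannulation with cyclopropyldiphenylsulfonium tetrafluoroborate and KOH in DMSO gives the oxaspiropentane F4, which LiBF4 rearranges to the 2,2-disubstituted cyclobutanone F5 (both epimers at the new quaternary carbon). NaBH4 gives the cyclobutanol F6, and the known Co(acac)2/O2 radical ring expansion of cyclobutanols gives 21 together with its C6 epimer F7. The epimers are carried through steps 13 and 15 and separated by HPLC at the stage of 26.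

Step 15 (proposed new method). The confined acid may not ionise the peroxy-acetate cleanly at low temperature, or may give low selectivity at C3/C2. The fallback uses only known chemistry, sets out from 21 and comes back at 26. 21 reacts through its open form 20 with methyl 2-(triphenyl-λ5-phosphanylidene)propanoate in a Wittig reaction to give methyl (2E,6R)-8-[(1S)-2,2-dimethyl-6-methylidene-1-(triethylsilyloxy)cyclohexyl]-6-hydroperoxy-2,6-dimethyloct-2-enoate F8. Et2NH in CF3CH2OH then effects the intramolecular peroxy-Michael cyclisation to 26 together with its C2/C3 diastereomers F9, from which 26 is isolated by HPLC.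

Step 5. The Sharpless epoxidation of the hindered, conjugated dienol 8 may be slow or only moderately selective, and the tertiary vinyl epoxide 9 is acid-labile. The fallback sets out from 3 and comes back at 11 by a racemic synthesis and resolution. 3 is α-methylenated (paraformaldehyde, i-Pr2NH·CF3CO2H, THF, reflux) to 2,2-dimethyl-6-methylidenecyclohexan-1-one F1. Vinylmagnesium bromide with CeCl3 (THF, −78 °C) adds 1,2 to give 11 together with its enantiomer (1R)-1-ethenyl-2,2-dimethyl-6-methylidenecyclohexan-1-ol F2, and preparative chromatography on a chiral stationary phase gives 11.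

Further compounds
F1 | step 5 | 2,2-dimethyl-6-methylidenecyclohexan-1-one | C=C1CCCC(C)(C)C1=O
F2 | step 5 | (1R)-1-ethenyl-2,2-dimethyl-6-methylidenecyclohexan-1-ol | C=C1CCCC(C)(C)[C@]1(O)C=C
F3 | step 12 | 4-[(1S)-2,2-dimethyl-6-methylidene-1-(triethylsilyloxy)cyclohexyl]butan-2-one | C=C1CCCC(C)(C)[C@@]1(O[Si](CC)(CC)CC)CCC(C)=O
F4 | step 12 | 2-{2-[(1S)-2,2-dimethyl-6-methylidene-1-(triethylsilyloxy)cyclohexyl]ethyl}-2-methyl-1-oxaspiro[2.2]pentane (epimers at C2) | C=C1CCCC(C)(C)[C@@]1(O[Si](CC)(CC)CC)CCC1(C)OC12CC2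
F5 | step 12 | 2-{2-[(1S)-2,2-dimethyl-6-methylidene-1-(triethylsilyloxy)cyclohexyl]ethyl}-2-methylcyclobutan-1-one (epimers at C2) | C=C1CCCC(C)(C)[C@@]1(O[Si](CC)(CC)CC)CCC1(C)CCC1=O
F6 | step 12 | 2-{2-[(1S)-2,2-dimethyl-6-methylidene-1-(triethylsilyloxy)cyclohexyl]ethyl}-2-methylcyclobutan-1-ol (stereoisomer mixture) | C=C1CCCC(C)(C)[C@@]1(O[Si](CC)(CC)CC)CCC1(C)CCC1O
F7 | step 12 | (6R)-6-{2-[(1S)-2,2-dimethyl-6-methylidene-1-(triethylsilyloxy)cyclohexyl]ethyl}-6-methyl-1,2-dioxan-3-ol (C6 epimer of 21) | C=C1CCCC(C)(C)[C@@]1(O[Si](CC)(CC)CC)CC[C@]1(C)CCC(O)OO1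
F8 | step 15 | methyl (2E,6R)-8-[(1S)-2,2-dimethyl-6-methylidene-1-(triethylsilyloxy)cyclohexyl]-6-hydroperoxy-2,6-dimethyloct-2-enoate | C=C1CCCC(C)(C)[C@@]1(O[Si](CC)(CC)CC)CC[C@](C)(OO)CC/C=C(\C)C(=O)OC
F9 | step 15 | methyl 2-[(6R)-6-{2-[(1S)-2,2-dimethyl-6-methylidene-1-(triethylsilyloxy)cyclohexyl]ethyl}-6-methyl-1,2-dioxan-3-yl]propanoate (C2/C3 diastereomers of 26) | C=C1CCCC(C)(C)[C@@]1(O[Si](CC)(CC)CC)CC[C@@]1(C)CCC(C(C)C(=O)OC)OO1
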